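**Retrosynthetic overview**

1. Feature: in ring B the two fully substituted ring-fusion carbons C5 (OH) and C10 (CH3) lie between the C6–C7 ethano unit and the C8/C9 pair that carries C12 and C11. With the alkene moved to C8=C9, ring B is a cyclohexene that opens by retro-[4+2] across C5–C10 and C6–C7.
2. Endgame: dialdehyde from the 11,12-diol, C1 coumarate by late acylation, C9 set in the Δ8→Δ7 deconjugation while C11 is tied to O1 as a γ-lactone.
3. Key disconnection: rings A and B are closed together (no ring exists before step 14) by an intramolecular inverse-demand Diels–Alder reaction of an acyclic triene: diester diene C7=C8–C9=C10, silyl enol ether C5=C6, tether C1–C4.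
4. Triene: Stille coupling (C8–C9) of an α-iodo enoate, made by syn-carbocupration/iodination of an (R)-γ-silyloxy ynoate, with an α-stannyl acrylate; C1 comes from asymmetric transfer hydrogenation of an ynone.
5. Chain C1–C6: Michael addition of 3-methylbutan-2-one to methyl acrylate.

Key step: step 14

Remark: drimane numbering (C1 O-acyl, C4 CMe2, C5 OH, C10 CH3, C9–C11, C8–C12) is used for all intermediates, acyclic ones included. The enol ether carries SiMe3 so that the group placed under the diene is small and O5 is freed under mild conditions.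

**Route**

Step 1
Reactants: 1 3-methylbutan-2-one; 2 methyl acrylate
Product: 3 methyl 4,4-dimethyl-5-oxohexanoate
Conditions: 1 (3 equiv), KOtBu (5 mol%), tBuOH, 25 °C
Reagents that add atoms: none
Why: Base-catalysed Michael addition in which the ketone reacts through its more substituted (thermodynamic) enolate, so the new bond forms at the methine carbon and creates the C4 gem-dimethyl group, while catalytic base and excess ketone keep the adduct from closing by Claisen condensation.

Step 2
Reactants: 3 methyl 4,4-dimethyl-5-oxohexanoate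
Product: 4 methyl 4-methyl-4-(2-methyl-1,3-dioxolan-2-yl)pentanoate
Conditions: (Me3SiOCH2)2, TMSOTf (5 mol%), CH2Cl2, −78 → −20 °C
Reagents that add atoms: 1,2-bis(trimethylsilyloxy)ethane C[Si](C)(C)OCCO[Si](C)(C)C
Why: Silyl-transfer ketalisation masks the hindered C5 ketone without touching the methyl ester, so that the organolithium and cuprate steps ahead meet no free ketone.

Step 3
Reactants: 4 methyl 4-methyl-4-(2-methyl-1,3-dioxolan-2-yl)pentanoate
Product: 5 N-methoxy-N,4-dimethyl-4-(2-methyl-1,3-dioxolan-2-yl)pentanamide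
Conditions: MeNH(OMe)·HCl, iPrMgCl, THF, −20 → 0 °C
Reagents that add atoms: N,O-dimethylhydroxylamine hydrochloride CNOC.Cl
Why: Direct aminolysis of the methyl ester by the chloromagnesium amide of N,O-dimethylhydroxylamine gives the Weinreb amide.

Step 4
Reactants: 5 Weinreb amide; 6 ethynyltrimethylsilane
Product: 8 6-methyl-6-(2-methyl-1,3-dioxolan-2-yl)-1-(trimethylsilyl)hept-1-yn-3-one, via lithium (trimethylsilyl)acetylide 7 (not isolated)
Conditions: 6, nBuLi, THF, −78 °C; then 5, −78 → 0 °C; aq. NH4Cl
Reagents that add atoms: none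
Why: Weinreb ketone synthesis, in which the lithium acetylide adds once and the chelated tetrahedral adduct holds until work-up, so no tertiary alcohol forms.

Step 5
Reactants: 8 ynone
Product: 9 (3R)-6-methyl-6-(2-methyl-1,3-dioxolan-2-yl)-1-(trimethylsilyl)hept-1-yn-3-ol
Conditions: Ru[(R,R)-TsNCHPhCHPhNH](p-cymene) (1 mol%), iPrOH, 25 °C
Reagents that add atoms: none
Why: Noyori asymmetric transfer hydrogenation of an ynone, in which the (R,R)-TsDPEN ruthenium hydride reduces the carbonyl face that places the alkyne next to the arene ligand and should set C1 as (R) (OH > alkynyl > CH2), the same sense in which the (S,S) catalyst gives (S)-alkynyl carbinols.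

Step 6
Reactants: 9 propargylic alcohol
Product: 10 (3R)-3-[(tert-butyldimethylsilyl)oxy]-6-methyl-6-(2-methyl-1,3-dioxolan-2-yl)-1-(trimethylsilyl)hept-1-yne
Conditions: TBSCl, imidazole, DMF, 25 °C
Reagents that add atoms: tert-butyldimethylsilyl chloride CC(C)(C)[Si](C)(C)Cl
Why: Standard silylation of the secondary propargylic alcohol with a group that is a poor leaving group in the cuprate step.

Step 7
Reactants: 10 bis-silyl compound
Product: 11 (3R)-3-[(tert-butyldimethylsilyl)oxy]-6-methyl-6-(2-methyl-1,3-dioxolan-2-yl)hept-1-yne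
Conditions: K2CO3, MeOH, 25 °C
Reagents that add atoms: none
Why: Methanolysis of the C(sp)–SiMe3 bond under mild base, to which the silyl ether and the dioxolane are stable.

Step 8
Reactants: 11 terminal alkyne
Product: 13 methyl (4R)-4-[(tert-butyldimethylsilyl)oxy]-7-methyl-7-(2-methyl-1,3-dioxolan-2-yl)oct-2-ynoate, via lithium acetylide 12 (not isolated)
Conditions: nBuLi, THF, −78 °C; ClCO2Me, −78 → 0 °C
Reagents that add atoms: methyl chloroformate COC(=O)Cl
Why: Deprotonation of the terminal alkyne and C-acylation of the acetylide with the chloroformate gives the ynoate that carries C11.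

Step 9
Reactants: 13 ynoate
Product: 15 methyl (2E,4R)-4-[(tert-butyldimethylsilyl)oxy]-2-iodo-3,7-dimethyl-7-(2-methyl-1,3-dioxolan-2-yl)oct-2-enoate, via lithium alkenyl(methyl)cuprate 14 (not isolated)
Conditions: Me2CuLi (from MeLi, CuI), THF, −78 °C; then I2, THF, −78 → −40 °C
Reagents that add atoms: lithium dimethylcuprate [Li+].C[Cu-]C; iodine II
Why: Conjugate syn-carbocupration of the ynoate puts the methyl group on C10 and copper on C9 on the same side, and iodinolysis of the alkenylcopper at low temperature goes with retention, so iodine ends up cis to the new methyl and the C1 chain cis to the ester.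

Step 10
Reactants: 15 ketal iodide
Product: 16 methyl (2E,4R)-4-[(tert-butyldimethylsilyl)oxy]-2-iodo-3,7,7-trimethyl-8-oxonon-2-enoate
Conditions: PPTS, acetone–H2O (10:1), 56 °C
Reagents that add atoms: water O
Why: Acid-catalysed hydrolysis of the dioxolane under conditions mild enough for the secondary silyl ether, the alkenyl iodide and the enoate.

Step 11
Reactants: 17 methyl propiolate
Product: 18 methyl 2-(tributylstannyl)prop-2-enoate
Conditions: Bu3SnH, Pd(PPh3)4 (2 mol%), THF, 0 → 25 °C
Reagents that add atoms: tributyltin hydride CCCC[SnH](CCCC)CCCC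
Why: Palladium-catalysed hydrostannation of a propiolate is α-selective, with syn addition of Sn–H placing tin on the carbon that bears the ester.

Step 12
Reactants: 16 keto iodide; 18 stannyl acrylate
Product: 19 dimethyl (2Z)-2-[(3R)-3-[(tert-butyldimethylsilyl)oxy]-6,6-dimethyl-7-oxooctan-2-ylidene]-3-methylidenebutanedioate (C1 cis to the C9 ester, C10 methyl cis to C8)
Conditions: Pd2(dba)3 (5 mol%), AsPh3 (40 mol%), CuI (1 equiv), BHT, DMF, 45 °C
Reagents that add atoms: none
Why: Stille coupling with copper co-catalysis, in which CuI speeds up transmetalation of the α-stannyl acrylate and suppresses cine substitution, joins C9 to C8 with retention of the C9=C10 geometry.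

Step 13
Reactants: 19 keto diene diester
Product: 20 dimethyl (2Z)-2-[(3R)-3-[(tert-butyldimethylsilyl)oxy]-6,6-dimethyl-7-[(trimethylsilyl)oxy]oct-7-en-2-ylidene]-3-methylidenebutanedioate
Conditions: TMSOTf, Et3N, CH2Cl2, 0 °C; pentane, cold aq. NaHCO3 wash; used crude
Reagents that add atoms: trimethylsilyl trifluoromethanesulfonate C[Si](C)(C)OS(=O)(=O)C(F)(F)F
Why: Soft enolisation with silyl triflate and amine gives a single terminal silyl enol ether because the ketone can enolise only towards C6 (C4 is quaternary), and no strong base touches the acrylate.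

Step 14
Reactants: 20 silyl enol ether triene
Product: 21 dimethyl 1β-[(tert-butyldimethylsilyl)oxy]-5α-[(trimethylsilyl)oxy]drim-8-ene-11,12-dioate
Conditions: toluene (0.005 M), BHT (5 mol%), iPr2NEt (0.1 equiv), degassed, 120 °C, sealed tube
Reagents that add atoms: none
Why: Proposed new method: the electron-poor 2,3-bis(methoxycarbonyl)diene C7=C8–C9=C10 and the electron-rich silyl enol ether C5=C6 should combine in a concerted but strongly asynchronous inverse-electron-demand [4+2] cycloaddition, with the C6–C7 bond between the two unhindered CH2 termini running ahead and the crowded C5–C10 bond following in a transition state polarised towards a C5 silyloxycarbenium ion and a C8–C10 ester dienolate; the closest known reactions are intermolecular inverse-demand Diels–Alder additions of 2,3-bis(alkoxycarbonyl)buta-1,3-dienes to enol ethers and thermal intramolecular Diels–Alder reactions of deca-1,7,9-trienes, neither shown for a fully substituted diene terminus with a Z-methyl group. Ring B is closed as the six-membered cyclohexene of the cycloaddition and ring A is closed by the C5–C10 bond across the four-carbon tether C1–C4 (six-membered, type 1 mode with the tether on the diene terminus and on the internal dienophile carbon), helped by the Thorpe–Ingold effect of the C4 gem-dimethyl group. C10 (methyl β) and C5 (oxygen α) are set relative to each other by the transition state that has the tether exo and the small OSiMe3 group endo under the diene, the orientation that an enol ether oxygen prefers in inverse-demand additions, so the inside methyl on C10 and the oxygen on C5 end up anti (trans ring fusion). Their absolute sense follows from C1: A(1,3) strain with the cis C9 ester keeps the C1–H bond in the diene plane, puts the C1 silyloxy group pseudo-equatorial on the chair-like tether and leads the dienophile to the diene face that gives the 1β-oxygen cis to the 10β-methyl. The step needs exo/endo selectivity (trans over cis fusion) and π-facial selectivity, which rest on the endo preference of the silyloxy group, on the C1 stereocentre and on the defined C9=C10 geometry (tether trans to C8), and it has to outrun the [1,5]-hydrogen shift from the inside methyl, which matched electronics and the intramolecular setting should allow at about 120 °C.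

Step 15
Reactants: 21 cycloadduct
Product: 23 methyl 5α-hydroxy-11-oxo-1β,11-epoxydrim-8-en-12-oate (γ-lactone from C11 to O1), via diol diester 22 (not isolated)
Conditions: HF (48% aq.), MeCN, 0 → 25 °C; then PPTS (0.2 equiv), toluene, 60 °C
Reagents that add atoms: none
Why: Acidic fluoride removes both silyl groups and the freed 1β-hydroxyl, which sits peri to the C11 ester (about 2.5 Å away), closes the γ-lactone by intramolecular transesterification, while the 5α-hydroxyl cannot lactonise because that would need a bridgehead alkene.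

Step 16
Reactants: 23 Δ8 lactone
Product: 25 methyl 5α-hydroxy-11-oxo-1β,11-epoxydrim-7-en-12-oate (9α-H), via dilithium alkoxide dienolate 24 (not isolated)
Conditions: LiN(iPr)2 (2.5 equiv), THF, −78 °C; AcOH, THF, −78 °C
Reagents that add atoms: none
Why: Deconjugative protonation of an extended enolate, in which γ-deprotonation at C7 gives the lactone dienolate and kinetic protonation at the α carbon C9 moves the alkene to C7=C8 in conjugation with the C12 ester, and the new C9 centre can only be 9α-H because C11 is tied to the 1β-oxygen and the angular methyl shields the β face.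

Step 17
Reactants: 25 Δ7 lactone
Product: 26 drim-7-ene-1β,5α,11,12-tetraol (9α-H)
Conditions: LiAlH4, THF, 0 → 25 °C
Reagents that add atoms: none
Why: Hydride reduction of the lactone and 1,2-reduction of the enoate give the tetraol without touching C9 or the C7=C8 alkene.

Step 18
Reactants: 26 tetraol
Product: 27 11,12-bis[(triethylsilyl)oxy]drim-7-ene-1β,5α-diol
Conditions: Et3SiCl (2.2 equiv), imidazole, CH2Cl2, −20 → 0 °C
Reagents that add atoms: chlorotriethylsilane CC[Si](Cl)(CC)CC
Why: Selective silylation, since the two primary hydroxyls react far faster than the neopentylic secondary C1 hydroxyl and the tertiary C5 hydroxyl.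

Step 19
Reactants: 28 (E)-4-hydroxycinnamic acid
Product: 30 (E)-3-{4-[(tert-butyldimethylsilyl)oxy]phenyl}prop-2-enoic acid, via bis-silyl derivative 29 (not isolated)
Conditions: TBSCl (2.5 equiv), imidazole, DMF, 25 °C; then AcOH–THF–H2O (3:1:1), 25 °C
Reagents that add atoms: tert-butyldimethylsilyl chloride CC(C)(C)[Si](C)(C)Cl
Why: Exhaustive silylation of phenol and acid followed by selective hydrolysis of the labile silyl ester leaves the aryl silyl ether in place.

Step 20
Reactants: 27 diol; 30 silylated cinnamic acid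
Product: 32 1β-[(E)-3-{4-[(tert-butyldimethylsilyl)oxy]phenyl}prop-2-enoyloxy]-11,12-bis[(triethylsilyl)oxy]drim-7-en-5α-ol, via mixed anhydride 31 (not isolated)
Conditions: 30, 2,4,6-Cl3C6H2COCl, Et3N, THF, 25 °C; then 27, DMAP, toluene, 25 → 60 °C
Reagents that add atoms: none
Why: Yamaguchi esterification, in which DMAP attacks the mixed anhydride at the cinnamoyl carbonyl and the acylpyridinium acylates the hindered secondary C1 hydroxyl, while the tertiary C5 hydroxyl is inert and the E alkene is untouched.

Step 21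
Reactants: 32 bis-triethylsilyl ether
Product: 33 1β-[(E)-3-{4-[(tert-butyldimethylsilyl)oxy]phenyl}prop-2-enoyloxy]drim-7-ene-5α,11,12-triol
Conditions: PPTS, MeOH–CH2Cl2 (1:1), 0 °C
Reagents that add atoms: none
Why: Mild acidic methanolysis cleaves the primary triethylsilyl ethers while the aryl tert-butyldimethylsilyl ether and the cinnamate survive.

Step 22
Reactants: 33 triol
Product: 34 1β-[(E)-3-{4-[(tert-butyldimethylsilyl)oxy]phenyl}prop-2-enoyloxy]-5α-hydroxydrim-7-ene-11,12-dial
Conditions: (COCl)2, DMSO, CH2Cl2, −78 °C; Et3N, −78 → −40 °C; pH 7 buffer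
Reagents that add atoms: none
Why: Swern oxidation of both primary alcohols at low temperature should give the 11,12-dialdehyde without a lactol stage, with the amine present only in the cold to protect the epimerisable C9 centre, and the tertiary alcohol cannot be oxidised.

Step 23
Reactants: 34 silylated dialdehyde
Product: 35 1β-[(E)-4-hydroxycinnamoyloxy]-5α-hydroxydrim-7-ene-11,12-dial (target, CNP0323926.1)
Conditions: Bu4NF, AcOH (1:1.2), THF, 0 °C
Reagents that add atoms: none
Why: Buffered fluoride cleaves the aryl silyl ether quickly at 0 °C because phenoxide is a good leaving group, and the acetic acid buffer keeps C9 and the enal from base-induced epimerisation or aldol reactions.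

**Compound list**

1 | 3-methylbutan-2-one | CC(C)C(C)=O | starting material
2 | methyl acrylate | C=CC(=O)OC | starting material
3 | methyl 4,4-dimethyl-5-oxohexanoate | COC(=O)CCC(C)(C)C(C)=O | intermediate
4 | methyl 4-methyl-4-(2-methyl-1,3-dioxolan-2-yl)pentanoate | COC(=O)CCC(C)(C)C1(C)OCCO1 | intermediate
5 | N-methoxy-N,4-dimethyl-4-(2-methyl-1,3-dioxolan-2-yl)pentanamide | CON(C)C(=O)CCC(C)(C)C1(C)OCCO1 | intermediate
6 | ethynyltrimethylsilane | C#C[Si](C)(C)C | starting material
7 | lithium (trimethylsilyl)acetylide | [Li]C#C[Si](C)(C)C | intermediate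
8 | 6-methyl-6-(2-methyl-1,3-dioxolan-2-yl)-1-(trimethylsilyl)hept-1-yn-3-one | C[Si](C)(C)C#CC(=O)CCC(C)(C)C1(C)OCCO1 | intermediate
9 | (3R)-6-methyl-6-(2-methyl-1,3-dioxolan-2-yl)-1-(trimethylsilyl)hept-1-yn-3-ol | C[Si](C)(C)C#C[C@H](O)CCC(C)(C)C1(C)OCCO1 | intermediate
10 | (3R)-3-[(tert-butyldimethylsilyl)oxy]-6-methyl-6-(2-methyl-1,3-dioxolan-2-yl)-1-(trimethylsilyl)hept-1-yne | C[Si](C)(C)C#C[C@H](O[Si](C)(C)C(C)(C)C)CCC(C)(C)C1(C)OCCO1 | intermediate
11 | (3R)-3-[(tert-butyldimethylsilyl)oxy]-6-methyl-6-(2-methyl-1,3-dioxolan-2-yl)hept-1-yne | C#C[C@H](O[Si](C)(C)C(C)(C)C)CCC(C)(C)C1(C)OCCO1 | intermediate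
12 | lithium acetylide of 11 | [Li]C#C[C@H](O[Si](C)(C)C(C)(C)C)CCC(C)(C)C1(C)OCCO1 | intermediate
13 | methyl (4R)-4-[(tert-butyldimethylsilyl)oxy]-7-methyl-7-(2-methyl-1,3-dioxolan-2-yl)oct-2-ynoate | COC(=O)C#C[C@H](O[Si](C)(C)C(C)(C)C)CCC(C)(C)C1(C)OCCO1 | intermediate
14 | lithium methyl cuprate of the syn adduct (copper on C9, cis to the new C10 methyl) | [Li+].COC(=O)/C([Cu-]C)=C(C)\[C@H](O[Si](C)(C)C(C)(C)C)CCC(C)(C)C1(C)OCCO1 | intermediate
15 | methyl (2E,4R)-4-[(tert-butyldimethylsilyl)oxy]-2-iodo-3,7-dimethyl-7-(2-methyl-1,3-dioxolan-2-yl)oct-2-enoate | COC(=O)/C(I)=C(C)\[C@H](O[Si](C)(C)C(C)(C)C)CCC(C)(C)C1(C)OCCO1 | intermediate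
16 | methyl (2E,4R)-4-[(tert-butyldimethylsilyl)oxy]-2-iodo-3,7,7-trimethyl-8-oxonon-2-enoate | COC(=O)/C(I)=C(C)\[C@H](O[Si](C)(C)C(C)(C)C)CCC(C)(C)C(C)=O | intermediate
17 | methyl propiolate | C#CC(=O)OC | starting material
18 | methyl 2-(tributylstannyl)prop-2-enoate | C=C(C(=O)OC)[Sn](CCCC)(CCCC)CCCC | intermediate
19 | dimethyl (2Z)-2-[(3R)-3-[(tert-butyldimethylsilyl)oxy]-6,6-dimethyl-7-oxooctan-2-ylidene]-3-methylidenebutanedioate | C=C(C(=O)OC)/C(C(=O)OC)=C(C)/[C@H](O[Si](C)(C)C(C)(C)C)CCC(C)(C)C(C)=O | intermediate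
20 | dimethyl (2Z)-2-[(3R)-3-[(tert-butyldimethylsilyl)oxy]-6,6-dimethyl-7-[(trimethylsilyl)oxy]oct-7-en-2-ylidene]-3-methylidenebutanedioate | C=C(O[Si](C)(C)C)C(C)(C)CC[C@@H](O[Si](C)(C)C(C)(C)C)/C(C)=C(\C(=O)OC)C(=C)C(=O)OC | intermediate
21 | dimethyl 1β-[(tert-butyldimethylsilyl)oxy]-5α-[(trimethylsilyl)oxy]drim-8-ene-11,12-dioate | CC1(C)CC[C@@H](O[Si](C)(C)C(C)(C)C)[C@]2(C)C(C(=O)OC)=C(C(=O)OC)CC[C@@]12O[Si](C)(C)C | intermediate
22 | dimethyl 1β,5α-dihydroxydrim-8-ene-11,12-dioate | CC1(C)CC[C@@H](O)[C@]2(C)C(C(=O)OC)=C(C(=O)OC)CC[C@@]12O | intermediate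
23 | methyl 5α-hydroxy-11-oxo-1β,11-epoxydrim-8-en-12-oate | CC1(C)CC[C@@H](O3)[C@]2(C)C(C3=O)=C(C(=O)OC)CC[C@@]12O | intermediate
24 | dilithium alkoxide dienolate of 23 | CC1(C)CC[C@@H](O3)[C@]2(C)C(=C3[O-])C(C(=O)OC)=CC[C@@]12[O-].[Li+].[Li+] | intermediate
25 | methyl 5α-hydroxy-11-oxo-1β,11-epoxydrim-7-en-12-oate (9α-H) | CC1(C)CC[C@@H](O3)[C@]2(C)[C@@H](C3=O)C(C(=O)OC)=CC[C@@]12O | intermediate
26 | drim-7-ene-1β,5α,11,12-tetraol (9α-H) | CC1(C)CC[C@@H](O)[C@]2(C)[C@@H](CO)C(CO)=CC[C@@]12O | intermediate
27 | 11,12-bis[(triethylsilyl)oxy]drim-7-ene-1β,5α-diol | CC1(C)CC[C@@H](O)[C@]2(C)[C@@H](CO[Si](CC)(CC)CC)C(CO[Si](CC)(CC)CC)=CC[C@@]12O | intermediate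
28 | (E)-4-hydroxycinnamic acid | O=C(O)/C=C/c1ccc(O)cc1 | starting material
29 | tert-butyldimethylsilyl (E)-3-{4-[(tert-butyldimethylsilyl)oxy]phenyl}prop-2-enoate | CC(C)(C)[Si](C)(C)OC(=O)/C=C/c1ccc(O[Si](C)(C)C(C)(C)C)cc1 | intermediate
30 | (E)-3-{4-[(tert-butyldimethylsilyl)oxy]phenyl}prop-2-enoic acid | O=C(O)/C=C/c1ccc(O[Si](C)(C)C(C)(C)C)cc1 | intermediate
31 | mixed anhydride of 30 with 2,4,6-trichlorobenzoic acid | O=C(OC(=O)c1c(Cl)cc(Cl)cc1Cl)/C=C/c1ccc(O[Si](C)(C)C(C)(C)C)cc1 | intermediate
32 | 1β-[(E)-3-{4-[(tert-butyldimethylsilyl)oxy]phenyl}prop-2-enoyloxy]-11,12-bis[(triethylsilyl)oxy]drim-7-en-5α-ol | CC1(C)CC[C@@H](OC(=O)/C=C/c3ccc(O[Si](C)(C)C(C)(C)C)cc3)[C@]2(C)[C@@H](CO[Si](CC)(CC)CC)C(CO[Si](CC)(CC)CC)=CC[C@@]12O | intermediate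
33 | 1β-[(E)-3-{4-[(tert-butyldimethylsilyl)oxy]phenyl}prop-2-enoyloxy]drim-7-ene-5α,11,12-triol | CC1(C)CC[C@@H](OC(=O)/C=C/c3ccc(O[Si](C)(C)C(C)(C)C)cc3)[C@]2(C)[C@@H](CO)C(CO)=CC[C@@]12O | intermediate
34 | 1β-[(E)-3-{4-[(tert-butyldimethylsilyl)oxy]phenyl}prop-2-enoyloxy]-5α-hydroxydrim-7-ene-11,12-dial | CC1(C)CC[C@@H](OC(=O)/C=C/c3ccc(O[Si](C)(C)C(C)(C)C)cc3)[C@]2(C)[C@@H](C=O)C(C=O)=CC[C@@]12O | intermediate
35 | 1β-[(E)-4-hydroxycinnamoyloxy]-5α-hydroxydrim-7-ene-11,12-dial (CNP0323926.1) | CC1(C)CC[C@@H](OC(=O)/C=C/c2ccc(O)cc2)[C@]2(C)[C@@H](C=O)C(C=O)=CC[C@@]12O | target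

**Step count**

Total: 23 steps. Longest linear sequence: 21 steps (steps 1–10, 12–18 and 20–23; steps 11 and 19 make the coupling partners 18 and 30).

**Steps most likely to fail**

Step 14 (carries the label "Proposed new method:"). The inside methyl on C10 disfavours the s-cis diene, so a [1,5]-hydrogen shift from that methyl, oligomerisation through the acrylate unit or loss of the enol silyl group may outrun cycloaddition. Poor exo/endo selectivity would give the cis-fused isomer. The fallback builds ring A first and ring B by a normal-demand intermolecular Diels–Alder reaction, all by known reaction types; it sets out from keto ester 3 and comes back at lactone 23. NaOMe in MeOH/toluene closes 3 by intramolecular Claisen condensation to 4,4-dimethylcyclohexane-1,3-dione F1. C-Methylation (MeI, K2CO3, acetone) gives 2,4,4-trimethylcyclohexane-1,3-dione F2. Isobutanol/TsOH gives the vinylogous ester 3-(2-methylpropoxy)-2,6,6-trimethylcyclohex-2-en-1-one F3, with the alkoxy group on the carbonyl remote from the gem-dimethyl group. Addition of CH2=CHMgBr/CeCl3 and acidic work-up (1,2-addition, enol ether hydrolysis, dehydration with carbonyl transposition) gives 3-ethenyl-2,4,4-trimethylcyclohex-2-en-1-one F4. Corey–Bakshi–Shibata reduction with the (S)-2-methyl-oxazaborolidine and BH3·SMe2 should give (1R)-3-ethenyl-2,4,4-trimethylcyclohex-2-en-1-ol F5, which is silylated (TBSCl, imidazole) to the diene tert-butyldimethylsilyl ether F6. Diels–Alder reaction of F6 with dimethyl acetylenedicarboxylate (toluene, 110 °C), anti to the silyloxy group, should give dimethyl 1β-[(tert-butyldimethylsilyl)oxy]drima-5,8-diene-11,12-dioate F7. Markovnikov hydration of C5=C6 by hydrogen-atom transfer (Mn(dpm)3, PhSiH3, O2; then P(OEt)3), with oxygen entering C5 from the α face opposite the angular methyl, gives dimethyl 1β-[(tert-butyldimethylsilyl)oxy]-5α-hydroxydrim-8-ene-11,12-dioate F8. The conditions of step 15 (HF, then PPTS) convert F8 into 23.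

Step 12. Transmetalation of the electron-poor α-stannyl acrylate to a hindered, tetrasubstituted alkenylpalladium iodide may be too slow, so protodestannylation, homocoupling or cine substitution take over, or the diene oligomerises under the coupling conditions. The fallback introduces C8 as a CH2CO2Me group and methylenates it afterwards; it sets out from ketal iodide 15 and comes back at keto diene 19. Negishi-type coupling of 15 with the Reformatsky reagent BrZnCH2CO2Me (Pd2(dba)3, P(tBu)3, THF) gives the alkylidenesuccinate dimethyl (2Z)-2-[(3R)-3-silyloxy-6-methyl-6-(2-methyl-1,3-dioxolan-2-yl)heptan-2-ylidene]butanedioate F9. Enolisation at C8 (LiN(SiMe3)2, THF, −78 °C) and Mannich reaction with CH2=NMe2+ I− give the C8 dimethylaminomethyl derivative F10 (mixture at C8). N-Methylation (MeI) and elimination (NaHCO3) give the diene diester ketal F11. PPTS in wet acetone removes the dioxolane and gives 19.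

Step 20. Acylation may stall at the neopentylic C1 hydroxyl, which is flanked by the angular methyl and the peri CH2OSiEt3 group, so that the mixed anhydride is consumed unproductively. The fallback assembles the cinnamate on the alcohol from a small acyl group; it sets out from diol 27 and comes back at ester 32. Esterification of 27 with diethylphosphonoacetic acid (EDC·HCl, DMAP, CH2Cl2) gives 1β-[(diethoxyphosphoryl)acetoxy]-11,12-bis[(triethylsilyl)oxy]drim-7-en-5α-ol F12. Horner–Wadsworth–Emmons olefination with 4-[(tert-butyldimethylsilyl)oxy]benzaldehyde (LiCl, DBU, MeCN) gives the (E)-cinnamate 32.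

**Further compounds**

F1 | step 14 | 4,4-dimethylcyclohexane-1,3-dione | CC1(C)CCC(=O)CC1=O
F2 | step 14 | 2,4,4-trimethylcyclohexane-1,3-dione | CC1C(=O)CCC(C)(C)C1=O
F3 | step 14 | 3-(2-methylpropoxy)-2,6,6-trimethylcyclohex-2-en-1-one | CC1=C(OCC(C)C)CCC(C)(C)C1=O
F4 | step 14 | 3-ethenyl-2,4,4-trimethylcyclohex-2-en-1-one | C=CC1=C(C)C(=O)CCC1(C)C
F5 | step 14 | (1R)-3-ethenyl-2,4,4-trimethylcyclohex-2-en-1-ol | C=CC1=C(C)[C@H](O)CCC1(C)C
F6 | step 14 | tert-butyl{[(1R)-3-ethenyl-2,4,4-trimethylcyclohex-2-en-1-yl]oxy}dimethylsilane | C=CC1=C(C)[C@H](O[Si](C)(C)C(C)(C)C)CCC1(C)C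
F7 | step 14 | dimethyl 1β-[(tert-butyldimethylsilyl)oxy]drima-5,8-diene-11,12-dioate | CC1(C)CC[C@@H](O[Si](C)(C)C(C)(C)C)[C@]2(C)C(C(=O)OC)=C(C(=O)OC)CC=C12
F8 | step 14 | dimethyl 1β-[(tert-butyldimethylsilyl)oxy]-5α-hydroxydrim-8-ene-11,12-dioate | CC1(C)CC[C@@H](O[Si](C)(C)C(C)(C)C)[C@]2(C)C(C(=O)OC)=C(C(=O)OC)CC[C@@]12O
F9 | step 12 | dimethyl (2Z)-2-[(3R)-3-[(tert-butyldimethylsilyl)oxy]-6-methyl-6-(2-methyl-1,3-dioxolan-2-yl)heptan-2-ylidene]butanedioate | COC(=O)C/C(C(=O)OC)=C(C)/[C@H](O[Si](C)(C)C(C)(C)C)CCC(C)(C)C1(C)OCCO1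
F10 | step 12 | dimethyl (2Z)-2-[(3R)-3-[(tert-butyldimethylsilyl)oxy]-6-methyl-6-(2-methyl-1,3-dioxolan-2-yl)heptan-2-ylidene]-3-[(dimethylamino)methyl]butanedioate | COC(=O)C(CN(C)C)/C(C(=O)OC)=C(C)/[C@H](O[Si](C)(C)C(C)(C)C)CCC(C)(C)C1(C)OCCO1
F11 | step 12 | dimethyl (2Z)-2-[(3R)-3-[(tert-butyldimethylsilyl)oxy]-6-methyl-6-(2-methyl-1,3-dioxolan-2-yl)heptan-2-ylidene]-3-methylidenebutanedioate | C=C(C(=O)OC)/C(C(=O)OC)=C(C)/[C@H](O[Si](C)(C)C(C)(C)C)CCC(C)(C)C1(C)OCCO1
F12 | step 20 | 1β-[(diethoxyphosphoryl)acetoxy]-11,12-bis[(triethylsilyl)oxy]drim-7-en-5α-ol | CC1(C)CC[C@@H](OC(=O)CP(=O)(OCC)OCC)[C@]2(C)[C@@H](CO[Si](CC)(CC)CC)C(CO[Si](CC)(CC)CC)=CC[C@@]12O
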